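**Retrosynthetic overview** (chain numbered C1 = ketone carbon to C18 = methyl)
1. Enabling feature: the C9 carbinol is homoallylic to the C6=C7 Z-alkene, so O–C9–C8–C7=C6 is the retron of an allyl transfer. With boron on C6, the atoms B, O, C9, C8, C7 and C6 form a six-membered chair.
2. Key disconnection C8–C9: (2E,4Z,7Z)-deca-2,4,7-trienal (C9–C18) plus a C6-stereogenic secondary allylboronate (C1–C8, carrying the silylated phloroglucinol ketone). One operation gives the C–C bond, the 9R centre and the 6Z alkene.
3. Boronate: enantioselective copper-catalysed SN2′ borylation of a Z-allylic carbonate. The carbonate comes from Z-selective cross-metathesis of an aryl hexenyl ketone, made by Grignard addition to silylated 2,4,6-trihydroxybenzaldehyde and oxidation.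
4. Trienal: Z-selective Wittig reaction of the (Z)-hex-3-enyl ylide with fumaraldehyde mono(dimethyl acetal), then acetal hydrolysis.
5. No ring is built; the benzene-1,3,5-triol ring is bought. Its two ortho silyloxy groups shield the C1 ketone, so only the aldehyde accepts the allyl group. The last step is buffered fluoride desilylation.

Key step: step 11

Assumption: the absolute sense of both chiral catalysts is taken from their behaviour with simple substrates ((S,S)-QuinoxP* with a Z-carbonate gives the R boronate; (R)-TRIP delivers allyl groups to the Re face of enals); if an analytical check of 10 or 19 shows the opposite sense, the mirror-image ligand or acid is used and nothing else changes.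

**Step 1**
Reactants: 1 2,4,6-trihydroxybenzaldehyde
Product: 2 2,4,6-tris(tert-butyldimethylsilyloxy)benzaldehyde
Conditions: TBSCl (3.6 equiv), imidazole, DMF, rt to 40 °C
Reagents that add atoms: tert-butyldimethylsilyl chloride (TBSCl), CC(C)(C)[Si](C)(C)Cl
Why: Imidazole-promoted silyl ether formation masks all three phenols with a group that later falls to buffered fluoride, so no acid has to touch the dienyl carbinol of the target.

**Step 2**
Reactants: 2 2,4,6-tris(tert-butyldimethylsilyloxy)benzaldehyde; 3 6-bromohex-1-ene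
Product: 5 rac-1-[2,4,6-tris(tert-butyldimethylsilyloxy)phenyl]hept-6-en-1-ol, via hex-5-enylmagnesium bromide 4 (not isolated)
Conditions: Mg, THF, rt; then 2, THF, −78 to −40 °C; pH 7 phosphate buffer at −40 °C
Reagents that add atoms: none
Why: Grignard addition to the aldehyde brings in C2–C7 at once; the carbinol centre forms racemic and is erased in step 3, and the cold neutral quench should keep the ortho silyl groups from migrating to the new alkoxide.

**Step 3**
Reactants: 5 rac-1-[2,4,6-tris(tert-butyldimethylsilyloxy)phenyl]hept-6-en-1-ol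
Product: 6 1-[2,4,6-tris(tert-butyldimethylsilyloxy)phenyl]hept-6-en-1-one
Conditions: n-Pr4N[RuO4] (5 mol%), N-methylmorpholine N-oxide, 4 Å MS, CH2Cl2, rt
Reagents that add atoms: none
Why: The Ley–Griffith oxidation is neutral, so the acid-labile electron-rich benzylic alcohol should go to the aryl ketone without ionisation, leaving the terminal alkene and silyl ethers untouched.

**Step 4**
Reactants: 6 1-[2,4,6-tris(tert-butyldimethylsilyloxy)phenyl]hept-6-en-1-one; 7 (Z)-but-2-ene-1,4-diol
Product: 8 (6Z)-8-hydroxy-1-[2,4,6-tris(tert-butyldimethylsilyloxy)phenyl]oct-6-en-1-one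
Conditions: Ru(=CH-C6H4-2-O-i-Pr)(SIMes)(3,6-dichlorobenzene-1,2-dithiolate) (5 mol%), 7 (2 equiv), THF, rt
Reagents that add atoms: none
Why: In this stereoretentive Z-selective olefin cross-metathesis the dithiolate ligand forces the metallacyclobutane substituents to one side, so the Z geometry of the diol passes to the new C6=C7 bond; the remote hindered ketone and aryl silyl ethers do not engage the catalyst.

**Step 5**
Reactants: 8 (6Z)-8-hydroxy-1-[2,4,6-tris(tert-butyldimethylsilyloxy)phenyl]oct-6-en-1-one
Product: 9 methyl (2Z)-8-oxo-8-[2,4,6-tris(tert-butyldimethylsilyloxy)phenyl]oct-2-en-1-yl carbonate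
Conditions: ClCO2Me, pyridine, CH2Cl2, 0 °C
Reagents that add atoms: methyl chloroformate, COC(=O)Cl
Why: O-acylation of the primary allylic alcohol installs a leaving group that later breaks down to CO2 and methoxide, which turns over the copper catalyst without added base.

**Step 6**
Reactants: 9 methyl (2Z)-8-oxo-8-[2,4,6-tris(tert-butyldimethylsilyloxy)phenyl]oct-2-en-1-yl carbonate
Product: 10 (6R)-6-(4,4,5,5-tetramethyl-1,3,2-dioxaborolan-2-yl)-1-[2,4,6-tris(tert-butyldimethylsilyloxy)phenyl]oct-7-en-1-one
Conditions: Cu(O-t-Bu) (5 mol%), (S,S)-QuinoxP* (2,3-bis(tert-butylmethylphosphino)quinoxaline, 5 mol%), B2pin2 (1.5 equiv), THF, 0 °C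
Reagents that add atoms: bis(pinacolato)diboron, CC1(C)OB(OC1(C)C)B1OC(C)(C)C(C)(C)O1
Why: In this enantioselective allylic (SN2′) boryl substitution by monovalent copper, the ligated Cu–Bpin species adds across the Z-alkene with boron at C6 on the face chosen by the P-stereogenic bisphosphine, and β-elimination of the carbonate gives the C7=C8 vinyl group and the 6R centre; the shielded ketone and aryl silyl ethers should be inert under these base-free conditions.

**Step 7**
Reactants: 11 (Z)-hex-3-en-1-ol
Product: 12 (Z)-1-iodohex-3-ene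
Conditions: I2, PPh3, imidazole, CH2Cl2, 0 °C
Reagents that add atoms: iodine, II
Why: Appel-type iodination proceeds by SN2 displacement of the alkoxyphosphonium ion at a primary carbon and leaves the Z-alkene untouched.

**Step 8**
Reactants: 12 (Z)-1-iodohex-3-ene
Product: 13 [(Z)-hex-3-enyl]triphenylphosphonium iodide
Conditions: PPh3, MeCN, reflux
Reagents that add atoms: triphenylphosphine, c1ccc(cc1)P(c1ccccc1)c1ccccc1
Why: SN2 quaternisation of triphenylphosphine by a primary iodide is the standard preparation of a Wittig salt.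

**Step 9**
Reactants: 13 [(Z)-hex-3-enyl]triphenylphosphonium iodide; 14 (E)-4,4-dimethoxybut-2-enal
Product: 16 (2E,4Z,7Z)-1,1-dimethoxydeca-2,4,7-triene, via (Z)-hex-3-enylidenetriphenylphosphorane 15 (not isolated)
Conditions: NaN(SiMe3)2, THF, −78 °C; then 14, −78 °C to rt
Reagents that add atoms: none
Why: The Wittig olefination of a non-stabilised ylide under lithium-free kinetic control should give the new C4=C5 bond as the Z isomer, while the E-enal alkene, the existing Z-alkene and the acetal are not affected.

**Step 10**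
Reactants: 16 (2E,4Z,7Z)-1,1-dimethoxydeca-2,4,7-triene
Product: 17 (2E,4Z,7Z)-deca-2,4,7-trienal
Conditions: 10% aq oxalic acid on SiO2, CH2Cl2, 0 °C; used at once
Reagents that add atoms: water, O
Why: Acetal hydrolysis runs through a dienyl-stabilised oxocarbenium ion that forms so readily that a weak supported acid at low temperature suffices, which limits 4Z to 4E isomerisation.

**Step 11**
Reactants: 10 (6R)-6-(4,4,5,5-tetramethyl-1,3,2-dioxaborolan-2-yl)-1-[2,4,6-tris(tert-butyldimethylsilyloxy)phenyl]oct-7-en-1-one (1.2 equiv); 17 (2E,4Z,7Z)-deca-2,4,7-trienal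
Product: 19 (6Z,9R,10E,12Z,15Z)-9-hydroxy-1-[2,4,6-tris(tert-butyldimethylsilyloxy)phenyl]octadeca-6,10,12,15-tetraen-1-one, via O-pinacolboryl ether 18 (not isolated)
Conditions: (R)-TRIP (3,3′-bis(2,4,6-triisopropylphenyl)-1,1′-binaphthyl-2,2′-diyl hydrogen phosphate, 10 mol%), 4 Å MS, toluene, −30 °C; then aq NaHCO3
Reagents that add atoms: none
Why: The phosphoric acid hydrogen-bonds to a boronate oxygen (its P=O contacting the formyl H), boron binds the aldehyde oxygen, and the allyl group passes from boron to C9 with allylic transposition (syn-SE2′) through a closed Zimmerman–Traxler chair made of B, O, C9, C8, C7 and C6, giving boryl ether 18, which the bicarbonate wash hydrolyses to 19. The closest known reaction type is the chiral-phosphoric-acid-catalysed Z-selective allylboration of aldehydes, enals included, with α-substituted secondary allyl pinacolboronates. No ring is closed in the product, since the six-membered array exists only in the transition state. The new C9 centre is controlled by the boron-bearing C6 centre of 10 (1,3-chirality transfer: with the trienyl group equatorial and the C1–C5 chain axial, (R)-10 reaches only the Re face of 17, which gives 9R) and is reinforced by the matched (R)-acid, which prefers the same face. The 6Z geometry follows from the axial position of the C5 chain, taken to avoid the pinacol methyl groups, whereas the chair with that chain equatorial would lead through the catalyst-disfavoured Si face to the 6E,9S isomer, and residual (S)-10 is diverted to a separable 6E isomer. The selectivities needed are aldehyde over ketone (C1 is flanked by two ortho silyloxy groups and allylboronates ignore ketones at this temperature), 1,2- over 1,4-addition and γ- over α-attack (both enforced by the cyclic transition state), and retention of the 2E,4Z,7Z geometry (no metal, no base, a weak acid, low temperature).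

**Step 12**
Reactants: 19 (6Z,9R,10E,12Z,15Z)-9-hydroxy-1-[2,4,6-tris(tert-butyldimethylsilyloxy)phenyl]octadeca-6,10,12,15-tetraen-1-one
Product: 20 (6Z,9R,10E,12Z,15Z)-9-hydroxy-1-(2,4,6-trihydroxyphenyl)octadeca-6,10,12,15-tetraen-1-one
Conditions: n-Bu4NF (3.3 equiv), AcOH (3.3 equiv), THF, 0 °C
Reagents that add atoms: none
Why: Fluoride-induced desilylation of aryl silyl ethers is fast because phenoxide is a good leaving group, and the acetic acid buffer keeps the medium near neutral, so the skipped diene, the E,Z-diene and the 9R dienyl carbinol should be neither isomerised nor ionised.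

**Compound list**
1 | 2,4,6-trihydroxybenzaldehyde | O=Cc1c(O)cc(O)cc1O | starting material
2 | 2,4,6-tris(tert-butyldimethylsilyloxy)benzaldehyde | O=Cc1c(O[Si](C)(C)C(C)(C)C)cc(O[Si](C)(C)C(C)(C)C)cc1O[Si](C)(C)C(C)(C)C | intermediate
3 | 6-bromohex-1-ene | C=CCCCCBr | starting material
4 | hex-5-enylmagnesium bromide (not isolated) | C=CCCCC[Mg]Br | intermediate
5 | rac-1-[2,4,6-tris(tert-butyldimethylsilyloxy)phenyl]hept-6-en-1-ol | C=CCCCCC(O)c1c(O[Si](C)(C)C(C)(C)C)cc(O[Si](C)(C)C(C)(C)C)cc1O[Si](C)(C)C(C)(C)C | intermediate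
6 | 1-[2,4,6-tris(tert-butyldimethylsilyloxy)phenyl]hept-6-en-1-one | C=CCCCCC(=O)c1c(O[Si](C)(C)C(C)(C)C)cc(O[Si](C)(C)C(C)(C)C)cc1O[Si](C)(C)C(C)(C)C | intermediate
7 | (Z)-but-2-ene-1,4-diol | OC/C=C\CO | starting material
8 | (6Z)-8-hydroxy-1-[2,4,6-tris(tert-butyldimethylsilyloxy)phenyl]oct-6-en-1-one | OC/C=C\CCCCC(=O)c1c(O[Si](C)(C)C(C)(C)C)cc(O[Si](C)(C)C(C)(C)C)cc1O[Si](C)(C)C(C)(C)C | intermediate
9 | methyl (2Z)-8-oxo-8-[2,4,6-tris(tert-butyldimethylsilyloxy)phenyl]oct-2-en-1-yl carbonate | COC(=O)OC/C=C\CCCCC(=O)c1c(O[Si](C)(C)C(C)(C)C)cc(O[Si](C)(C)C(C)(C)C)cc1O[Si](C)(C)C(C)(C)C | intermediate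
10 | (6R)-6-(4,4,5,5-tetramethyl-1,3,2-dioxaborolan-2-yl)-1-[2,4,6-tris(tert-butyldimethylsilyloxy)phenyl]oct-7-en-1-one | C=C[C@H](B1OC(C)(C)C(C)(C)O1)CCCCC(=O)c1c(O[Si](C)(C)C(C)(C)C)cc(O[Si](C)(C)C(C)(C)C)cc1O[Si](C)(C)C(C)(C)C | intermediate
11 | (Z)-hex-3-en-1-ol | CC/C=C\CCO | starting material
12 | (Z)-1-iodohex-3-ene | CC/C=C\CCI | intermediate
13 | [(Z)-hex-3-enyl]triphenylphosphonium iodide | CC/C=C\CC[P+](c1ccccc1)(c1ccccc1)c1ccccc1.[I-] | intermediate
14 | (E)-4,4-dimethoxybut-2-enal (fumaraldehyde mono(dimethyl acetal)) | COC(OC)/C=C/C=O | starting material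
15 | (Z)-hex-3-enylidenetriphenylphosphorane (not isolated) | CC/C=C\CC=P(c1ccccc1)(c1ccccc1)c1ccccc1 | intermediate
16 | (2E,4Z,7Z)-1,1-dimethoxydeca-2,4,7-triene | CC/C=C\C/C=C\C=C\C(OC)OC | intermediate
17 | (2E,4Z,7Z)-deca-2,4,7-trienal | CC/C=C\C/C=C\C=C\C=O | intermediate
18 | O-pinacolboryl ether of 19 (not isolated) | CC/C=C\C/C=C\C=C\[C@H](OB1OC(C)(C)C(C)(C)O1)C/C=C\CCCCC(=O)c1c(O[Si](C)(C)C(C)(C)C)cc(O[Si](C)(C)C(C)(C)C)cc1O[Si](C)(C)C(C)(C)C | intermediate
19 | (6Z,9R,10E,12Z,15Z)-9-hydroxy-1-[2,4,6-tris(tert-butyldimethylsilyloxy)phenyl]octadeca-6,10,12,15-tetraen-1-one | CC/C=C\C/C=C\C=C\[C@H](O)C/C=C\CCCCC(=O)c1c(O[Si](C)(C)C(C)(C)C)cc(O[Si](C)(C)C(C)(C)C)cc1O[Si](C)(C)C(C)(C)C | intermediate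
20 | (6Z,9R,10E,12Z,15Z)-9-hydroxy-1-(2,4,6-trihydroxyphenyl)octadeca-6,10,12,15-tetraen-1-one | CC/C=C\C/C=C\C=C\[C@H](O)C/C=C\CCCCC(=O)c1c(O)cc(O)cc1O | target

**Total step count:** 12. **Longest linear sequence:** 8 (steps 1–6, 11, 12).

**Steps most likely to fail**

**Step 11.** Two things may go wrong. Some reaction may leak through the chair with the C1–C5 chain equatorial, which loses the 6Z geometry. Transfer from the hindered secondary boronate may also be slow, leaving 17 with the acid long enough for the 4Z alkene to drift to 4E.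

The fallback sets out from 9 and 17 and comes back at 19. It moves the stereochemical load from the reagent to the catalyst and enlarges the boron ligand.
- Carbonate 9 is borylated without a chiral ligand (CuCl, Xantphos, KO-t-Bu, bis(3,4-diethylhexane-3,4-diolato)diboron, THF). This gives racemic 6-(4,4,5,5-tetraethyl-1,3,2-dioxaborolan-2-yl)-1-[2,4,6-tris(tert-butyldimethylsilyloxy)phenyl]oct-7-en-1-one F1.
- About two equivalents of F1 are offered to 17 with (R)-TRIP in toluene at low temperature. This is a kinetic resolution of a racemic secondary allylboronate.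
- Only the R enantiomer has a chair that satisfies both the acid (Re face) and the bulkier diol (chain axial). It gives the O-(tetraethyldioxaborolanyl) ether of 19 F2, and aqueous work-up gives 19. The S enantiomer stays behind.

**Step 10.** The risk is acid-promoted isomerisation of the 4Z alkene during or after acetal cleavage.

The fallback sets out from 13 and comes back at 17. It uses no acid at any point.
- Ylide 15, made from 13 as in step 9, is condensed with commercial ethyl (E)-4-oxobut-2-enoate to give ethyl (2E,4Z,7Z)-deca-2,4,7-trienoate F3.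
- i-Bu2AlH (CH2Cl2, −78 °C) gives (2E,4Z,7Z)-deca-2,4,7-trien-1-ol F4.
- MnO2 (CH2Cl2, rt) gives 17.

**Step 4.** The risks are low turnover of the dithiolate catalyst, homodimerisation of 6, and erosion of stereoretention.

The fallback sets out from 6 and 7 and comes back at 10. It removes the need for a Z-alkene and bypasses 8 and 9.
- Diol 7 is converted with methyl chloroformate and pyridine into (Z)-but-2-ene-1,4-diyl dimethyl dicarbonate F5.
- Cross-metathesis of 6 with F5 under thermodynamic control (second-generation Grubbs catalyst, CH2Cl2, reflux) gives methyl (2E)-8-oxo-8-[2,4,6-tris(tert-butyldimethylsilyloxy)phenyl]oct-2-en-1-yl carbonate F6.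
- An enantioselective boryl substitution suited to E-allylic carbonates then gives 10 directly. It uses a chiral N-heterocyclic carbene copper catalyst (chiral imidazolinium salt, Cu(OTf)2, NaOMe, B2pin2, DME, −30 °C).

**Further compounds**
F1 | step 11 | racemic 6-(4,4,5,5-tetraethyl-1,3,2-dioxaborolan-2-yl)-1-[2,4,6-tris(tert-butyldimethylsilyloxy)phenyl]oct-7-en-1-one | C=CC(B1OC(CC)(CC)C(CC)(CC)O1)CCCCC(=O)c1c(O[Si](C)(C)C(C)(C)C)cc(O[Si](C)(C)C(C)(C)C)cc1O[Si](C)(C)C(C)(C)C
F2 | step 11 | O-(tetraethyldioxaborolanyl) ether of 19 | CC/C=C\C/C=C\C=C\[C@H](OB1OC(CC)(CC)C(CC)(CC)O1)C/C=C\CCCCC(=O)c1c(O[Si](C)(C)C(C)(C)C)cc(O[Si](C)(C)C(C)(C)C)cc1O[Si](C)(C)C(C)(C)C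
F3 | step 10 | ethyl (2E,4Z,7Z)-deca-2,4,7-trienoate | CC/C=C\C/C=C\C=C\C(=O)OCC
F4 | step 10 | (2E,4Z,7Z)-deca-2,4,7-trien-1-ol | CC/C=C\C/C=C\C=C\CO
F5 | step 4 | (Z)-but-2-ene-1,4-diyl dimethyl dicarbonate | COC(=O)OC/C=C\COC(=O)OC
F6 | step 4 | methyl (2E)-8-oxo-8-[2,4,6-tris(tert-butyldimethylsilyloxy)phenyl]oct-2-en-1-yl carbonate | COC(=O)OC/C=C/CCCCC(=O)c1c(O[Si](C)(C)C(C)(C)C)cc(O[Si](C)(C)C(C)(C)C)cc1O[Si](C)(C)C(C)(C)C
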